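The rate constants come from no measurement; the rest is arithmetic.

If the reagent is charged into a second phase and has to cross before it meets starting material, I reckon its level in the reaction phase first.

    starting material + protic impurity → quenched substrate (k1 = 0.208 /M/s)
    2 reagent in the reaction phase → homo dimer (k2 = 0.276 /M/s)
    starting material + target → side product (k3 = 0.374 /M/s)
    starting material + reagent in the reaction phase → target (k4 = 0.793 /M/s)
    reagent in the reaction phase ⇌ reagent in the second phase, rate k5*([reagent in the reaction phase] - [reagent in the second phase]/K5) per volume of the first phase (K5 = 22.0, k5 = 0.275 /s)
    target → decomposed product (k6 = 0.0315 /s)
    target ⇌ product in the second phase, rate k7*([target] - [product in the second phase]/K7) per volume of the first phase (K7 = 0.58, k7 = 0.0299 /s)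

starting material 0.055 M; reagent in the second phase 1.80 equiv; protic impurity 0.0550 M; time 50 s; volume of the second phase over the first 0.50

- percent here means starting material units held: one side product counts as two
- what is said of target includes product in the second phase
- two of one species on the left: rate k times its square, two consumed each time
- in the second phase: reagent in the second phase, product in the second phase; everything else is in the first
- charges count per volume of the first phase; a concentration in a rate is the amount of a species over the volume of its own phase; every rate counts per litre of the first phase
- run time (flask): 50 s

- midnight: doubling the transfer coefficient of step 7, all else as stated
- dawn: doubling the transfer coefficient of step 5, all else as stated
- dusk: doubling the amount of reagent in the second phase, all else as stated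

- amount of target and product in the second phase together at 50 s, in percent of the starting material charged
- the change that raises the amount of target and product in the second phase together at 50 s, in percent of the starting material charged most ("none" if none brings more than 2 percentage points) (midnight / dawn / dusk / none)
- amount of target and product in the second phase together at 50 s, in percent of the starting material charged, after dusk

Before I take any number, I ask what each would do if it were off. The equilibrium [reagent in the reaction phase] is the second-phase concentration over the partition ratio, so an error in that ratio or in the reagent charge passes in full into this level. The reagent's transfer coefficient counts for little, since crossing takes about 3.64 s, far less than the run of 50 s. Dimerisation counts for little too, draining at 0.00497 /s at the partition level against that coefficient of 0.275 /s. The target's transfer coefficient moves target between two forms that are both counted, so I leave it out of my sum. The constants of target formation, quench, decomposition and side reaction enter directly.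

Now the number. The partition level is 0.00900 M. Divided by one plus the drain to target at charge, 0.0436 /s, over the transfer coefficient, it gives 0.00777 M. This is the working level, the mean that replaces the curve of [reagent in the reaction phase].

With it and the impurity held at charge, starting material falls pseudo-first-order at 0.0176 /s, and target is lost at 0.0452 /s. These two exponentials give 6.93%. The errors pull apart: the held impurity understates the yield, while the lag and the reagent drawn off overstate it. Doubling the working level by dusk gives 11.9%, whereas dawn lifts the level by a factor of just 1.07. I choose dusk.

The forecast gives 7.8%, names dusk and gives 13.6% after it, holding that “Doubling the reagent roughly doubles its level”. Its yields stand above mine.

The simulation gives 7.78%, dusk with a gain of 5.8 percentage points, and 13.6%, so the forecast holds, and my two exponentials reach the same choice. In this flask [reagent in the reaction phase] reads 0.00699 M at 25.0 s and 0.00681 M at 50.0 s, against the working level of 0.00777 M. At the later time, each step taken net, it is made 0.960 times as fast as it is used up.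

In the neighbour with 0.014 M of starting material, where the impurity stands at 3.93 equiv, the working level is 0.00220 M and the same sum gives 2.73%. The simulation of that neighbour reads 0.00198 M of reagent in the reaction phase at 50.0 s and 2.80% of target and product in the second phase together.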